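Count turnovers, and read where the count stops. The turnover number N is the D converted per catalyst charged.

| setting | noon | dusk | flask |
|---|---|---|---|
| D | 0.0020 M | 0.0020 M | 0.0020 M |
| Z | 2 mM | 3 mM | 2.00 mM |
| E | 20 µM | 20 µM | 20 µM |
| remark | the very flask that is asked about, followed so far | run made earlier |  |
| time |  |  | 2.5 min |
| volume of the second phase over the first |  |  | 0.25 |

- noon (time / s: D / %, Q / %): 12.0: 22.0, 76.2; 25.0: 14.6, 85.3; 30.0: 13.3, 86.1; 50.0: 13.5, 86.5
- dusk (time / s: D / %, Q / %): 15.0: 14.3, 85.6; 30.0: 3.7, 94.9; 50.0: 2.7, 98.2; 60.0: 2.0, 97.3

(standard deviation of a reading: 0.5 percentage points)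

- in the second phase: Z, X; everything else is in the first
- charges count per volume of the first phase; a concentration in a rate is the amount of a species over the volume of its own phase; every rate counts per litre of the first phase
- reactions considered so far: D + G -> Q + E; E -> L; E + Z <-> G + X
- the earlier runs hold the two phases in the same ratio of volumes as the flask asked about

- conversion of D at 2.5 min
- amount of Q at 2.5 min, in percent of the D charged
- amount of Q if the flask were left three thousand times as long, in percent of the D charged

In the noon run, N stands at 78.0 by 12.0 s, an average of 6.50 s⁻¹. By 25.0 s it stands at 85.4, which is close to the knee. D then reads 13.3% and 13.5%, flat within the scatter. Take the level as a fraction f = 13.4% of D left. Z was charged equal to D, so about 0.268 mM of Z remains too, and the noon run has stopped with both reagents present. The asked flask repeats noon, and 2.5 min lies beyond 50.0 s, so I expect 86.6% conversion, holding later.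

To reach other charges, assume a pre-equilibrium in E + Z ⇌ G + X, so that E over G follows X over Z. Each D converted then costs catalyst in proportion to X/(Z·D). With D and Z charged equal, these costs add up to w(1/f − 1 + ln f), which equals the E charged at the stop. The noon level thus gives the cost constant w = 4.49 µM.

The forecast gives 86.7% conversion, 86.5% of Q and 86.8% in the long run. Its ground: “The stall must therefore be catalyst death through E → L.”

The flask gives 87.2%, 87.2% and 87.2%.

    D + G → Q + E (k = 7700 M⁻¹ s⁻¹)
    E → L (k = 0.440 s⁻¹)
    E + Z ⇌ G + X (K = 14.0, k = 1.40 × 10⁶ M⁻¹ s⁻¹)

In this flask at 0.0629 min, G falls back 40 times faster than it goes on, and L holds >99.9% of the catalyst by 1.25 min. Put this flask's residue of D into the sum, and w(1/f − 1 + ln f) comes to 21.4 µM, where 20 µM of E was charged.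

For the neighbour with 5.0 × 10⁻⁵ M of E, w asks for 1/f − 1 + ln f = 11.1. Trial gives f = 6.77%, with N at 37.3. The computed neighbour ends with 6.61% of D.

The numbers in the tables are simulated for substances that don't exist, and the scatter is random.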